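Read the rise of target in two runs that differ in the charge of free catalyst and in nothing else, and take from them what a change of that charge does to the flask at 20% conversion.

| setting | delta | zeta | flask |
|---|---|---|---|
| substrate | 0.19 M | 0.19 M | 0.19 M |
| reagent | 0.38 M | 0.38 M | 0.380 M |
| free catalyst | 0.055 mM | 0.22 mM | 0.11 mM |
| added ligand | 0.16 mM | 0.16 mM | 0.16 mM |
| remark | run made earlier | run made earlier |  |

| delta: time / h | delta: target / % | zeta: time / h | zeta: target / % |
|---|---|---|---|
| 1.50 | 4.8 | 1.00 | 14.2 |
| 4.00 | 9.1 | 2.00 | 24.1 |
| 8.00 | 16.1 | 5.00 | 44.5 |
| 12.0 | 22.3 | 12.0 | 71.1 |

(each reading ± 0.3 percentage points)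



- factor on the rate of making target when 20% of the substrate are converted if free catalyst is charged twice over
- factor on the rate when 20% of the substrate are converted if free catalyst is charged at 0.60 mM instead

Compare two rates. The delta run passes 20% between 8.00 h and 12.0 h, climbing by 0.0155 /h as a fraction of the substrate charged, and the zeta run passes it between 1.00 h and 2.00 h, climbing by 0.0990 /h. Both chords therefore read nearly the same amounts of substrate and reagent, so their ratio, 6.39, belongs to a catalyst charge raised by a factor of 4.00. Take from these the reading n = 1.34, the power to which the rate at one conversion follows the charge of free catalyst with the other charges as in these runs, its apparent order.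

Write the balance of free catalyst, the smaller charge in the flask at 0.11 mM against 0.16 mM of added ligand: catalyst charged equals catalyst at work plus catalyst held back. With n above one, the rate rises faster than the charge, which reads as a share at work that rises with the charge, and the added ligand, equal in both runs, is the likely holder. Doubling takes the flask to the charge of zeta, the upper end of the range read, so reckon 2.53; 0.60 mM lies beyond that range, and the same power gives 9.71, an extrapolation. The forecast, holding that “the added ligand ties up part of the catalyst reversibly”, gives 2.55 and 9.8.

The simulation gives 2.61 for doubling and 10.2 for 0.60 mM.

    substrate + free catalyst → catalyst intermediate A (k = 34.0 /M/min)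
    reagent + catalyst intermediate A ⇌ catalyst intermediate B (K = 7.30 /M, k = 1100 /M/min)
    catalyst intermediate B ⇌ free catalyst + target (K = 0.120 M, k = 11.0 /min)
    free catalyst + added ligand ⇌ idle complex (K = 30000 /M, k = 330 /M/min)

In the flask at 6.00 h, idle complex, an off-cycle form, holds 57.2% of the catalyst charged, while free catalyst stands at 19.4%. Turn both results back into the apparent order: beside the 1.34 read from delta and zeta, doubling the charge of free catalyst in the flask gives 1.38, and the step to 0.60 mM gives 1.37.

(The earlier runs and the new flask stem from a simulated flask from invented constants, noise included.)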